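The data were computed with constants of no real substance, noise included.

Time is the setting to watch: Monday's flask runs 12 min, twice Friday's, and target may not keep.

| flask | starting material | reagent in the second phase | remark | time | volume of the second phase over the first |
|---|---|---|---|---|---|
| alpha | 0.30 M | 1.4 M | run made earlier |  |  |
| Monday's | 0.10 M | 0.900 M |  | 12 min | 1.0 |
| Friday's | 0.30 M | 0.900 M |  | 6.0 min | 1.0 |

alpha run (percent of the starting material charged)

| time / min | target / % | starting material / % |
|---|---|---|
| 0.667 | 8.3 | 87.9 |
| 1.33 | 22.7 | 66.4 |
| 2.00 | 37.5 | 46.9 |
| 3.00 | 54.5 | 27.4 |
| 4.00 | 64.9 | 16.1 |

(each reading ± 0.3 percentage points)

- charges count per volume of the first phase; a concentration in a rate is the amount of a species over the volume of its own phase; every rate counts per litre of the first phase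
- the earlier runs hold the two phases in the same ratio of volumes as the flask asked about
- a reading or a percentage of target counts all its forms, free or not
- a reading of starting material is of its free form alone

- which one finishes higher in amount of target, in percent of the starting material charged ("neither" within 2 percentage points) (Monday's / Friday's / neither)
- amount of target at the end, in percent of the starting material charged, Monday's
- amount of target at the end, in percent of the starting material charged, Friday's

I take the alpha run in slow motion. In the first instants target reads 8.3% at 0.667 min. By 2.00 min about half of the starting material stands free, and the gap, what the two readings fail to account for, is 15.6%. At 4.00 min the gap is 19.0%. I treat it as a correction with two shares, one that follows the product of the two readings and shrinks as starting material goes, one that grows with the time target has stood. The second share's fraction of target lost per minute is the leak. In full charges, target-minutes by trapezoids are 0.332 min and 1.39 min. The readings at those two times give the two unknowns: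

gap = c × starting material × target + leak × target-minutes

leak = 0.0817 min⁻¹

This is a reading and carries their scatter. Assuming first order in reagent and in starting material, which is untested, alpha's half point of 2.00 min moves to 3.11 min in Monday's flask. As a rough reckoning, I let all of Monday's target stand from that point on:

target ≈ exp(−leak × (time − half point)) = 48.4%

The same scaling puts Friday's end at alpha's 3.86 min, beside its last reading, so for Friday's I expect about 64.9%, more than my Monday's figure.

The forecast says Monday's: 91% (85% to 95%) for Monday's and 64% (53% to 73%) for Friday's, reading “a dead-end loss competes with target formation”. Its Monday's figure stands above mine.

Monday's gives 59.2% and Friday's 63.8%, so Friday's ends higher.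

    reagent in the reaction phase ⇌ reagent in the second phase, rate k1*([reagent in the reaction phase] - [reagent in the second phase]/K1) per volume of the first phase (partition coefficient = 0.540, kL = 0.00140 s⁻¹)
    starting material + reagent in the reaction phase → target (k = 0.0340 L mol⁻¹ s⁻¹)
    target ⇌ product in the second phase, rate k3*([target] - [product in the second phase]/K3) per volume of the first phase (partition coefficient = 6.00, kL = 0.00180 s⁻¹)
    target → decomposed product (k = 0.00170 s⁻¹)
    starting material + target ⇌ idle adduct, settled at all times (K = 4.40 L mol⁻¹)

At its end, Monday's flask holds 39.0% of the charge as product in the second phase; with that and the target in idle adduct taken off, 20.2% of the charge stands as free target, against 49.3% at 6.00 min. Put on the mean free target, the leak gives 17 percentage points lost over that stretch, while decomposed product rises 21 points.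

Left until 20 min, Monday's flask holds 6.74% free target at the end, so the leak gives 50.4%. The computed result is 49.7%.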